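**Plan**

1. Retrosynthesis: the C6–C6' biaryl bond is cut last (Suzuki–Miyaura) into an aryl iodide and an aryl boronate that both come from one monomer. Each pyranone ring is then cut at C2–C3 and at O1–C8a, which leaves an acyclic α-keto ester (C2=O1 with the complete side chain) and a four-carbon C3–C4–C4a–C8a unit.
2. Enabling feature: in each benzene ring O1 (on C8a) and the phenol oxygen (on C5) flank the acyl-bearing C4a, so the ring is the aromatised form of a 2-acetylcyclohexane-1,3-dione. Carried at that oxidation level, C8a is the β-carbon of a vinylogous ester (electrophilic, OMe as leaving group) and C3 is the CH2 of a silyl enol ether (nucleophilic).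
3. Forward order: side chain first (α-keto ester), then the pyranone ring by a formal oxa-[4+2] annulation onto the cyclohexenone, then the benzene ring by dehydrogenation, iodination at C6, division into iodide and boronate (the boronate is debenzylated and lactonised), biaryl coupling, final hydrogenolysis.
4. Stereochemistry: the carbinol and methyl centres come from a (Z)-crotylboration under reagent control. C2 comes from polar Felkin–Anh addition to the ketone next to the benzyloxy centre. The biaryl axis has one ortho substituent per ring and is not a stereo element.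
5. Helpers: the cyclohexenone oxidation level, the OMe leaving group and the silyl group leave in the annulation and the dehydrogenation. The two benzyl groups keep the side chain of half A open and leave in the last step.

Key step: step 10

Remark: the crotylborane of step 1 is used as a separately prepared reagent solution (cis-2-butene, n-BuLi/KOt-Bu, (+)-Ipc2BOMe, BF3·OEt2, −78 °C); its preparation is not counted as a step.
Remark: the γ-hydroxy acid of the target is taken to be isolable without lactonisation as long as acid and heat are avoided.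

**Route**

Step 1
Reactants: 1 3-(trimethylsilyl)prop-2-ynal
Product: 2 (3R,4S)-4-methyl-1-(trimethylsilyl)hex-5-en-1-yn-3-ol
Conditions: (Z)-crotyl-B(Ipc)2 [Ipc from (−)-α-pinene], THF/Et2O, −78 °C; then 3 M NaOH, 30% H2O2, 0 °C
Reagents that add atoms: (Z)-crotyldiisopinocampheylborane, C/C=C\CB([C@H]1C[C@H]2C[C@@H]([C@@H]1C)C2(C)C)[C@H]1C[C@H]2C[C@@H]([C@@H]1C)C2(C)C
Why: Brown crotylboration through a closed chair (Zimmerman–Traxler) transition state, in which the Z-crotyl geometry should give the syn pair and the isopinocampheyl groups from (−)-α-pinene should direct attack to the Re face of the aldehyde, setting C3 as R and C4 as S.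

Step 2
Reactants: 2 (3R,4S)-4-methyl-1-(trimethylsilyl)hex-5-en-1-yn-3-ol
Product: 3 [(3R,4S)-3-(benzyloxy)-4-methylhex-5-en-1-yn-1-yl]trimethylsilane
Conditions: BnOC(=NH)CCl3, TfOH (cat.), CH2Cl2/cyclohexane, 0 °C to rt
Reagents that add atoms: benzyl 2,2,2-trichloroacetimidate, N=C(OCc1ccccc1)C(Cl)(Cl)Cl
Why: acid-catalysed O-benzylation with the trichloroacetimidate, which uses no base and so should leave the alkynylsilane and both stereocentres untouched.

Step 3
Reactants: 3 [(3R,4S)-3-(benzyloxy)-4-methylhex-5-en-1-yn-1-yl]trimethylsilane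
Product: 4 (3S,4R)-4-(benzyloxy)-3-methyl-6-(trimethylsilyl)hex-5-yn-1-ol
Conditions: 9-BBN, THF, 0 °C to rt; then 30% H2O2, aq. NaOAc, 0 °C
Reagents that add atoms: hydrogen peroxide, OO
Why: anti-Markovnikov hydroboration–oxidation, in which 9-BBN should react with the terminal alkene far faster than with the hindered silyl alkyne; no stereocentre is formed or touched.

Step 4
Reactants: 4 (3S,4R)-4-(benzyloxy)-3-methyl-6-(trimethylsilyl)hex-5-yn-1-ol
Product: 5 (3S,4R)-4-(benzyloxy)-3-methyl-6-(trimethylsilyl)hex-5-ynoic acid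
Conditions: TEMPO (cat.), PhI(OAc)2, MeCN/H2O, rt
Reagents that add atoms: water, O
Why: nitroxyl-catalysed oxidation of the primary alcohol through the aldehyde hydrate to the acid, under conditions that should spare the benzyl ether and the silyl alkyne.

Step 5
Reactants: 5 (3S,4R)-4-(benzyloxy)-3-methyl-6-(trimethylsilyl)hex-5-ynoic acid
Product: 6 benzyl (3S,4R)-4-(benzyloxy)-3-methyl-6-(trimethylsilyl)hex-5-ynoate
Conditions: BnOH, EDCI·HCl, DMAP (cat.), CH2Cl2, rt
Reagents that add atoms: benzyl alcohol, OCc1ccccc1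
Why: Steglich esterification under near-neutral conditions, giving the ester that can be removed later by hydrogenolysis together with the benzyl ether.

Step 6
Reactants: 6 benzyl (3S,4R)-4-(benzyloxy)-3-methyl-6-(trimethylsilyl)hex-5-ynoate
Product: 7 benzyl (3S,4R)-4-(benzyloxy)-6-bromo-3-methylhex-5-ynoate
Conditions: NBS, AgNO3 (10 mol%), acetone, rt
Reagents that add atoms: N-bromosuccinimide, BrN1C(=O)CCC1=O
Why: silver-catalysed bromodesilylation of the alkynylsilane via the silver acetylide, a standard entry to 1-bromoalkynes.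

Step 7
Reactants: 7 benzyl (3S,4R)-4-(benzyloxy)-6-bromo-3-methylhex-5-ynoate
Product: 8 6-benzyl 1-methyl (3R,4S)-3-(benzyloxy)-4-methyl-2-oxohexanedioate
Conditions: KMnO4, NaHCO3, MgSO4, MeOH/H2O, 0 °C
Reagents that add atoms: potassium permanganate, [K+].[O-][Mn](=O)(=O)=O; methanol, CO
Why: permanganate oxidation of a 1-bromoalkyne to the α-keto acyl bromide, which methanol should trap as the α-keto methyl ester, the buffered medium protecting the enolisable α-benzyloxy centre.

Step 8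
Reactants: 9 2-acetylcyclohexane-1,3-dione
Product: 10 2-acetyl-3-methoxycyclohex-2-en-1-one
Conditions: Me3SiCHN2, MeOH/PhMe, 0 °C to rt
Reagents that add atoms: (trimethylsilyl)diazomethane, C[Si](C)(C)C=[N+]=[N-]
Why: O-methylation of the acidic endocyclic enol (a vinylogous acid) by the diazoalkane, which installs the leaving group on the future C8a.

Step 9
Reactants: 10 2-acetyl-3-methoxycyclohex-2-en-1-one
Product: 11 3-methoxy-2-{1-[(trimethylsilyl)oxy]ethenyl}cyclohex-2-en-1-one
Conditions: LiN(SiMe3)2, THF, −78 °C; Me3SiCl, −78 °C to 0 °C; used crude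
Reagents that add atoms: chlorotrimethylsilane, C[Si](C)(C)Cl
Why: kinetic deprotonation at the acetyl CH3 (the least hindered α-position, on the ketone twisted out of conjugation) and O-silylation, the usual way 1-alkoxy-3-silyloxy dienes are made from vinylogous esters.

Step 10
Reactants: 8 6-benzyl 1-methyl (3R,4S)-3-(benzyloxy)-4-methyl-2-oxohexanedioate; 11 3-methoxy-2-{1-[(trimethylsilyl)oxy]ethenyl}cyclohex-2-en-1-one
Product: 13 methyl (2S)-2-[(1R,2S)-1,4-bis(benzyloxy)-2-methyl-4-oxobutyl]-4,5-dioxo-3,4,5,6,7,8-hexahydro-2H-chromene-2-carboxylate, via aldol adduct 12 (not isolated)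
Conditions: BF3·OEt2, CH2Cl2, −78 °C; then CF3CO2H, −78 °C to 0 °C; aq. NaHCO3 work-up
Reagents that add atoms: none
Why: BF3 activates the ketone of 8 and the terminal CH2 of the silyl enol ether adds to it (Mukaiyama aldol, C3–C2 bond); under CF3CO2H the tertiary hydroxyl of 12 then adds to the β-carbon of the 2-acyl-3-methoxy-enone and methanol is expelled (O1–C8a bond), so the sequence is a stepwise formal oxa-[4+2] annulation. The closest known reaction type is the Lewis-acid aldol/cyclisation of 1-alkoxy-3-silyloxy-1,3-dienes with α-keto esters, which gives 2,2-disubstituted 2,3-dihydropyran-4-ones. The pyranone ring closes by a 6-endo-trig oxa-Michael addition followed by elimination, which becomes irreversible once methanol is lost. The new quaternary centre C2 is set in the aldol event by 1,2-induction from the (R)-benzyloxy centre: monodentate BF3 cannot form a chelate, so the polar Felkin–Anh transition state (C–OBn bond anti to the incoming carbon, approach past H) should expose the Re face of the ketone and give (S). The step needs this facial selectivity, attack on the ketone and not on the esters, and closure at C8a only; these are secured by the benzyloxy centre under non-chelating conditions, by the much higher electrophilicity of the 1,2-dicarbonyl ketone, and by C8a being the only carbon that carries a leaving group.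

Step 11
Reactants: 13 methyl (2S)-2-[(1R,2S)-1,4-bis(benzyloxy)-2-methyl-4-oxobutyl]-4,5-dioxo-3,4,5,6,7,8-hexahydro-2H-chromene-2-carboxylate
Product: 14 methyl (2S)-2-[(1R,2S)-1,4-bis(benzyloxy)-2-methyl-4-oxobutyl]-5-hydroxy-4-oxo-3,4-dihydro-2H-chromene-2-carboxylate
Conditions: Pd(O2CCF3)2 (5 mol%), 2-(dimethylamino)pyridine (10 mol%), TsOH·H2O (20 mol%), O2 (1 atm), DMSO, 80 °C
Reagents that add atoms: none
Why: aerobic palladium-catalysed dehydrogenation of a cyclohexenone to a phenol, in which a divalent palladium enolate at C6 loses the C7 hydride and the dienone tautomerises; the pyranone ring cannot be dehydrogenated because C2 is quaternary, so C2 is not put at risk.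

Step 12
Reactants: 14 methyl (2S)-2-[(1R,2S)-1,4-bis(benzyloxy)-2-methyl-4-oxobutyl]-5-hydroxy-4-oxo-3,4-dihydro-2H-chromene-2-carboxylate
Product: 15 methyl (2S)-2-[(1R,2S)-1,4-bis(benzyloxy)-2-methyl-4-oxobutyl]-5-hydroxy-6-iodo-4-oxo-3,4-dihydro-2H-chromene-2-carboxylate
Conditions: BnNMe3·ICl2, CaCO3, CH2Cl2/MeOH, rt
Reagents that add atoms: benzyltrimethylammonium dichloroiodate, C[N+](C)(C)Cc1ccccc1.Cl[I-]Cl
Why: electrophilic iodination of the hydrogen-bonded phenol, expected at C6 (ortho to the 5-OH and para to O1) by analogy with chelated 5-hydroxyflavonoids under this reagent and with the iodination of 3-alkoxyphenols.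

Step 13
Reactants: 15 methyl (2S)-2-[(1R,2S)-1,4-bis(benzyloxy)-2-methyl-4-oxobutyl]-5-hydroxy-6-iodo-4-oxo-3,4-dihydro-2H-chromene-2-carboxylate (one portion)
Product: 16 methyl (2S)-2-[(1R,2S)-1,4-bis(benzyloxy)-2-methyl-4-oxobutyl]-5-hydroxy-4-oxo-6-(4,4,5,5-tetramethyl-1,3,2-dioxaborolan-2-yl)-3,4-dihydro-2H-chromene-2-carboxylate
Conditions: B2pin2, Pd(dppf)Cl2 (5 mol%), KOAc, 1,4-dioxane, 80 °C
Reagents that add atoms: bis(pinacolato)diboron, CC1(C)OB(OC1(C)C)B1OC(C)(C)C(C)(C)O1
Why: Miyaura borylation of the aryl iodide with the weak base KOAc, which should leave the esters, the ketone and the base-sensitive C2–O1 bond alone.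

Step 14
Reactants: 16 methyl (2S)-2-[(1R,2S)-1,4-bis(benzyloxy)-2-methyl-4-oxobutyl]-5-hydroxy-4-oxo-6-(4,4,5,5-tetramethyl-1,3,2-dioxaborolan-2-yl)-3,4-dihydro-2H-chromene-2-carboxylate
Product: 18 methyl (2S)-5-hydroxy-2-[(2R,3S)-3-methyl-5-oxooxolan-2-yl]-4-oxo-6-(4,4,5,5-tetramethyl-1,3,2-dioxaborolan-2-yl)-3,4-dihydro-2H-chromene-2-carboxylate, via hydroxy acid 17 (not isolated)
Conditions: H2 (1 atm), Pd/C, EtOAc, rt; filter; then TsOH·H2O (5 mol%), CH2Cl2, rt
Reagents that add atoms: none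
Why: hydrogenolysis of the benzyl ether and benzyl ester frees the γ-hydroxy acid, and acid catalysis closes the γ-lactone (5-exo-trig acyl substitution) with retention at both stereocentres, which gives the cis-lactone of half B; the C–B bond should survive both operations.

Step 15
Reactants: 15 methyl (2S)-2-[(1R,2S)-1,4-bis(benzyloxy)-2-methyl-4-oxobutyl]-5-hydroxy-6-iodo-4-oxo-3,4-dihydro-2H-chromene-2-carboxylate (second portion); 18 methyl (2S)-5-hydroxy-2-[(2R,3S)-3-methyl-5-oxooxolan-2-yl]-4-oxo-6-(4,4,5,5-tetramethyl-1,3,2-dioxaborolan-2-yl)-3,4-dihydro-2H-chromene-2-carboxylate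
Product: 19 methyl (2S)-2-[(1R,2S)-1,4-bis(benzyloxy)-2-methyl-4-oxobutyl]-5-hydroxy-6-{(2S)-5-hydroxy-2-(methoxycarbonyl)-2-[(2R,3S)-3-methyl-5-oxooxolan-2-yl]-4-oxo-3,4-dihydro-2H-chromen-6-yl}-4-oxo-3,4-dihydro-2H-chromene-2-carboxylate
Conditions: Pd(OAc)2 (5 mol%), SPhos (10 mol%), K3PO4, PhMe/H2O (10:1), 60 °C
Reagents that add atoms: none
Why: Suzuki–Miyaura cross-coupling with a biaryl phosphine suited to ortho-substituted partners, the chelated free phenols being tolerated as in couplings of 5-hydroxyflavone halides; no stereo axis arises because each ring has only one ortho substituent other than H.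

Step 16
Reactants: 19 methyl (2S)-2-[(1R,2S)-1,4-bis(benzyloxy)-2-methyl-4-oxobutyl]-5-hydroxy-6-{(2S)-5-hydroxy-2-(methoxycarbonyl)-2-[(2R,3S)-3-methyl-5-oxooxolan-2-yl]-4-oxo-3,4-dihydro-2H-chromen-6-yl}-4-oxo-3,4-dihydro-2H-chromene-2-carboxylate
Product: 20 (3S,4R)-4-hydroxy-4-[(2S)-5-hydroxy-6-{(2S)-5-hydroxy-2-(methoxycarbonyl)-2-[(2R,3S)-3-methyl-5-oxooxolan-2-yl]-4-oxo-3,4-dihydro-2H-chromen-6-yl}-2-(methoxycarbonyl)-4-oxo-3,4-dihydro-2H-chromen-2-yl]-3-methylbutanoic acid (CNP0517857.1)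
Conditions: H2 (1 atm), Pd/C, EtOAc, rt; filtration and concentration below rt, no acid
Reagents that add atoms: none
Why: hydrogenolysis of the benzyl ether and benzyl ester under neutral conditions should release the hydroxy acid of half A without the acid, base or heat that would close it to the lactone, while the aryl ketones, the lactone of half B and the methyl esters are inert.

**Compound list**

1 | 3-(trimethylsilyl)prop-2-ynal | C[Si](C)(C)C#CC=O | starting material
2 | (3R,4S)-4-methyl-1-(trimethylsilyl)hex-5-en-1-yn-3-ol | C[Si](C)(C)C#C[C@H](O)[C@@H](C)C=C | intermediate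
3 | [(3R,4S)-3-(benzyloxy)-4-methylhex-5-en-1-yn-1-yl]trimethylsilane | C[Si](C)(C)C#C[C@H](OCc1ccccc1)[C@@H](C)C=C | intermediate
4 | (3S,4R)-4-(benzyloxy)-3-methyl-6-(trimethylsilyl)hex-5-yn-1-ol | C[Si](C)(C)C#C[C@H](OCc1ccccc1)[C@@H](C)CCO | intermediate
5 | (3S,4R)-4-(benzyloxy)-3-methyl-6-(trimethylsilyl)hex-5-ynoic acid | C[Si](C)(C)C#C[C@H](OCc1ccccc1)[C@@H](C)CC(=O)O | intermediate
6 | benzyl (3S,4R)-4-(benzyloxy)-3-methyl-6-(trimethylsilyl)hex-5-ynoate | C[Si](C)(C)C#C[C@H](OCc1ccccc1)[C@@H](C)CC(=O)OCc1ccccc1 | intermediate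
7 | benzyl (3S,4R)-4-(benzyloxy)-6-bromo-3-methylhex-5-ynoate | BrC#C[C@H](OCc1ccccc1)[C@@H](C)CC(=O)OCc1ccccc1 | intermediate
8 | 6-benzyl 1-methyl (3R,4S)-3-(benzyloxy)-4-methyl-2-oxohexanedioate | COC(=O)C(=O)[C@H](OCc1ccccc1)[C@@H](C)CC(=O)OCc1ccccc1 | intermediate
9 | 2-acetylcyclohexane-1,3-dione | CC(=O)C1C(=O)CCCC1=O | starting material
10 | 2-acetyl-3-methoxycyclohex-2-en-1-one | COC1=C(C(C)=O)C(=O)CCC1 | intermediate
11 | 3-methoxy-2-{1-[(trimethylsilyl)oxy]ethenyl}cyclohex-2-en-1-one | COC1=C(C(=C)O[Si](C)(C)C)C(=O)CCC1 | intermediate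
12 | 6-benzyl 1-methyl (2S,3R,4S)-3-(benzyloxy)-2-hydroxy-2-[2-(2-methoxy-6-oxocyclohex-1-en-1-yl)-2-oxoethyl]-4-methylhexanedioate (aldol adduct) | COC(=O)[C@@](O)([C@H](OCc1ccccc1)[C@@H](C)CC(=O)OCc1ccccc1)CC(=O)C1=C(OC)CCCC1=O | intermediate
13 | methyl (2S)-2-[(1R,2S)-1,4-bis(benzyloxy)-2-methyl-4-oxobutyl]-4,5-dioxo-3,4,5,6,7,8-hexahydro-2H-chromene-2-carboxylate | COC(=O)[C@@]1([C@H](OCc2ccccc2)[C@@H](C)CC(=O)OCc2ccccc2)CC(=O)C2=C(CCCC2=O)O1 | intermediate
14 | methyl (2S)-2-[(1R,2S)-1,4-bis(benzyloxy)-2-methyl-4-oxobutyl]-5-hydroxy-4-oxo-3,4-dihydro-2H-chromene-2-carboxylate | COC(=O)[C@@]1([C@H](OCc2ccccc2)[C@@H](C)CC(=O)OCc2ccccc2)CC(=O)c2c(cccc2O)O1 | intermediate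
15 | methyl (2S)-2-[(1R,2S)-1,4-bis(benzyloxy)-2-methyl-4-oxobutyl]-5-hydroxy-6-iodo-4-oxo-3,4-dihydro-2H-chromene-2-carboxylate | COC(=O)[C@@]1([C@H](OCc2ccccc2)[C@@H](C)CC(=O)OCc2ccccc2)CC(=O)c2c(ccc(I)c2O)O1 | intermediate
16 | methyl (2S)-2-[(1R,2S)-1,4-bis(benzyloxy)-2-methyl-4-oxobutyl]-5-hydroxy-4-oxo-6-(4,4,5,5-tetramethyl-1,3,2-dioxaborolan-2-yl)-3,4-dihydro-2H-chromene-2-carboxylate | COC(=O)[C@@]1([C@H](OCc2ccccc2)[C@@H](C)CC(=O)OCc2ccccc2)CC(=O)c2c(ccc(B3OC(C)(C)C(C)(C)O3)c2O)O1 | intermediate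
17 | (3S,4R)-4-hydroxy-4-[(2S)-5-hydroxy-2-(methoxycarbonyl)-4-oxo-6-(4,4,5,5-tetramethyl-1,3,2-dioxaborolan-2-yl)-3,4-dihydro-2H-chromen-2-yl]-3-methylbutanoic acid (hydroxy acid) | COC(=O)[C@@]1([C@H](O)[C@@H](C)CC(=O)O)CC(=O)c2c(ccc(B3OC(C)(C)C(C)(C)O3)c2O)O1 | intermediate
18 | methyl (2S)-5-hydroxy-2-[(2R,3S)-3-methyl-5-oxooxolan-2-yl]-4-oxo-6-(4,4,5,5-tetramethyl-1,3,2-dioxaborolan-2-yl)-3,4-dihydro-2H-chromene-2-carboxylate | COC(=O)[C@@]1([C@@H]2OC(=O)C[C@@H]2C)CC(=O)c2c(ccc(B3OC(C)(C)C(C)(C)O3)c2O)O1 | intermediate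
19 | methyl (2S)-2-[(1R,2S)-1,4-bis(benzyloxy)-2-methyl-4-oxobutyl]-5-hydroxy-6-{(2S)-5-hydroxy-2-(methoxycarbonyl)-2-[(2R,3S)-3-methyl-5-oxooxolan-2-yl]-4-oxo-3,4-dihydro-2H-chromen-6-yl}-4-oxo-3,4-dihydro-2H-chromene-2-carboxylate | COC(=O)[C@@]1([C@H](OCc2ccccc2)[C@@H](C)CC(=O)OCc2ccccc2)CC(=O)c2c(ccc(-c3ccc4c(c3O)C(=O)C[C@@](C(=O)OC)([C@@H]3OC(=O)C[C@@H]3C)O4)c2O)O1 | intermediate
20 | (3S,4R)-4-hydroxy-4-[(2S)-5-hydroxy-6-{(2S)-5-hydroxy-2-(methoxycarbonyl)-2-[(2R,3S)-3-methyl-5-oxooxolan-2-yl]-4-oxo-3,4-dihydro-2H-chromen-6-yl}-2-(methoxycarbonyl)-4-oxo-3,4-dihydro-2H-chromen-2-yl]-3-methylbutanoic acid | COC(=O)[C@@]1([C@H](O)[C@@H](C)CC(=O)O)CC(=O)c2c(ccc(-c3ccc4c(c3O)C(=O)C[C@@](C(=O)OC)([C@@H]3OC(=O)C[C@@H]3C)O4)c2O)O1 | target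

**Step count and risks**

Total steps: 16. Longest linear sequence: 14 (steps 1–7, then 10–16).

Risk 1, step 10. The aldol may show poor facial selectivity at C2, or the hindered tertiary hydroxyl may add too slowly to the vinylogous ester, so that the silyl enol ether is lost to protonation instead. The fallback replaces the cyclohexenone by an aromatic ring and closes the pyranone by nucleophilic aromatic substitution; it sets out from 8 and comes back to the route at 14. Commercial 1-(2-fluoro-6-hydroxyphenyl)ethan-1-one is protected (MOMCl, i-Pr2NEt, CH2Cl2) as 1-[2-fluoro-6-(methoxymethoxy)phenyl]ethan-1-one F1. This is converted (Me3SiOTf, Et3N, CH2Cl2, 0 °C) into its trimethylsilyl enol ether F2, which has only one enolisable position. Mukaiyama aldol of F2 with 8 (BF3·OEt2, CH2Cl2, −78 °C, same Felkin–Anh control) should give the β-hydroxy ketone F3. Cs2CO3 in DMF then closes the ring by intramolecular displacement of the fluoride ortho to the ketone to give the methoxymethyl-protected chromanone F4, and CF3CO2H in CH2Cl2 at 0 °C removes the acetal to give 14. Steps 8, 9 and 11 are then not needed.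

Risk 2, step 12. Iodination may occur in part at C8 (para to the phenol, ortho to O1) and the isomers may be hard to separate. The fallback brings the halogen in with an aromatic building block whose substitution pattern is fixed; it sets out from 8 and comes back to the route at 16 and at 19. 2-Bromo-5-fluorophenol is acetylated (Ac2O, pyridine) to 2-bromo-5-fluorophenyl acetate F5. Fries rearrangement (AlCl3, neat, 140 °C) moves the acetyl group to the only free ortho position and gives 1-(3-bromo-6-fluoro-2-hydroxyphenyl)ethan-1-one F6. MOMCl/i-Pr2NEt gives the methoxymethyl ether F7, and Me3SiOTf/Et3N gives its trimethylsilyl enol ether F8. Mukaiyama aldol of F8 with 8 (BF3·OEt2, −78 °C) gives the aldol F9, Cs2CO3/DMF closes the pyranone to the bromo chromanone F10, and CF3CO2H removes the acetal to give the 6-bromo analogue of 15, the bromophenol F11. F11 takes the place of 15 in step 13 (giving 16) and in step 15 (giving 19).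

Risk 3, step 15. The ortho-hydroxyaryl boronate may protodeboronate, and the aqueous base may open the lactone or trigger retro-oxa-Michael opening at C2. The fallback is a base-free Stille coupling with the roles of the halves exchanged; it sets out from 15 and comes back to the route at 19. One portion of 15 is debenzylated without loss of iodine (BCl3, pentamethylbenzene, CH2Cl2, −78 °C) and lactonised (TsOH cat., CH2Cl2) to the lactone iodide F12. A second portion of 15 is stannylated (Me3SnSnMe3, Pd(PPh3)4, PhMe, 90 °C) to the aryl trimethylstannane F13. Coupling of F12 with F13 (Pd(PPh3)4, CuI cat., DMF, 60 °C) gives 19. Steps 13 and 14 are then not needed.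

**Further compounds**

F1 | step 10 | 1-[2-fluoro-6-(methoxymethoxy)phenyl]ethan-1-one | CC(=O)c1c(F)cccc1OCOC
F2 | step 10 | {1-[2-fluoro-6-(methoxymethoxy)phenyl]ethenyl}oxy(trimethyl)silane | C=C(O[Si](C)(C)C)c1c(F)cccc1OCOC
F3 | step 10 | 6-benzyl 1-methyl (2S,3R,4S)-3-(benzyloxy)-2-{2-[2-fluoro-6-(methoxymethoxy)phenyl]-2-oxoethyl}-2-hydroxy-4-methylhexanedioate | COC(=O)[C@@](O)([C@H](OCc1ccccc1)[C@@H](C)CC(=O)OCc1ccccc1)CC(=O)c1c(F)cccc1OCOC
F4 | step 10 | methyl (2S)-2-[(1R,2S)-1,4-bis(benzyloxy)-2-methyl-4-oxobutyl]-5-(methoxymethoxy)-4-oxo-3,4-dihydro-2H-chromene-2-carboxylate | COC(=O)[C@@]1([C@H](OCc2ccccc2)[C@@H](C)CC(=O)OCc2ccccc2)CC(=O)c2c(cccc2OCOC)O1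
F5 | step 12 | 2-bromo-5-fluorophenyl acetate | CC(=O)Oc1cc(F)ccc1Br
F6 | step 12 | 1-(3-bromo-6-fluoro-2-hydroxyphenyl)ethan-1-one | CC(=O)c1c(F)ccc(Br)c1O
F7 | step 12 | 1-[3-bromo-6-fluoro-2-(methoxymethoxy)phenyl]ethan-1-one | CC(=O)c1c(F)ccc(Br)c1OCOC
F8 | step 12 | {1-[3-bromo-6-fluoro-2-(methoxymethoxy)phenyl]ethenyl}oxy(trimethyl)silane | C=C(O[Si](C)(C)C)c1c(F)ccc(Br)c1OCOC
F9 | step 12 | 6-benzyl 1-methyl (2S,3R,4S)-3-(benzyloxy)-2-{2-[3-bromo-6-fluoro-2-(methoxymethoxy)phenyl]-2-oxoethyl}-2-hydroxy-4-methylhexanedioate | COC(=O)[C@@](O)([C@H](OCc1ccccc1)[C@@H](C)CC(=O)OCc1ccccc1)CC(=O)c1c(F)ccc(Br)c1OCOC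
F10 | step 12 | methyl (2S)-2-[(1R,2S)-1,4-bis(benzyloxy)-2-methyl-4-oxobutyl]-6-bromo-5-(methoxymethoxy)-4-oxo-3,4-dihydro-2H-chromene-2-carboxylate | COC(=O)[C@@]1([C@H](OCc2ccccc2)[C@@H](C)CC(=O)OCc2ccccc2)CC(=O)c2c(ccc(Br)c2OCOC)O1
F11 | step 12 | methyl (2S)-2-[(1R,2S)-1,4-bis(benzyloxy)-2-methyl-4-oxobutyl]-6-bromo-5-hydroxy-4-oxo-3,4-dihydro-2H-chromene-2-carboxylate | COC(=O)[C@@]1([C@H](OCc2ccccc2)[C@@H](C)CC(=O)OCc2ccccc2)CC(=O)c2c(ccc(Br)c2O)O1
F12 | step 15 | methyl (2S)-5-hydroxy-6-iodo-2-[(2R,3S)-3-methyl-5-oxooxolan-2-yl]-4-oxo-3,4-dihydro-2H-chromene-2-carboxylate | COC(=O)[C@@]1([C@@H]2OC(=O)C[C@@H]2C)CC(=O)c2c(ccc(I)c2O)O1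
F13 | step 15 | methyl (2S)-2-[(1R,2S)-1,4-bis(benzyloxy)-2-methyl-4-oxobutyl]-5-hydroxy-4-oxo-6-(trimethylstannyl)-3,4-dihydro-2H-chromene-2-carboxylate | COC(=O)[C@@]1([C@H](OCc2ccccc2)[C@@H](C)CC(=O)OCc2ccccc2)CC(=O)c2c(ccc([Sn](C)(C)C)c2O)O1
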